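**Retrosynthetic overview**
1. Feature: C15–C4–C5–C10 is a four-carbon chain (secondary methyl C15 on C4, quaternary C5 carrying C14, ring-fusion C10) on the C5–C10 edge of ring B; it is carried as a cyclobutane whose C10–C15 bond is cut later to reveal the C4 methyl.
2. Late stage: C3–O ester by Mitsunobu inversion of a 3β-alcohol; O9 by α'-hydroxylation; C7=C11 by acetone aldol–dehydration; C8 carbonyl by 1,2-transposition of the C9 ketone through a diosphenol triflate, the resulting 9(10)-en-8-one being reduced to the trans ring fusion.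
3. Ring A: C1–C10 by intramolecular enolate alkylation with a chloroethyl arm, after SmI2 cleavage of C10–C15 of the cyclobutyl ketone.
4. Cyclobutane: C4–C5 and C10–C15 by enantioselective [2+2] photocycloaddition of 3-methylcyclohex-2-en-1-one (ring B) with 2-(2-chloroethyl)-2-vinyl-1,3-dioxolane (C1–C4 and C15).
5. Ring order: ring B (bought) → cyclobutane (step 4) → cyclobutane opened (step 5) → ring A (step 6).

Key step: step 4

Assumptions on the chemistry:
- Locants are those of the target skeleton (ring A = C1–C5, C10; ring B = C5–C10; C14 on C5, C15 on C4); β is the face of C14.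
- The antipode of the oxazaborolidine that gives (6S)-8 is chosen after a test run.
- The photoadduct is drawn as the exo isomer and compounds 10 and 11 as the cis-fused C10 epimer. The other C4 and C10 epimers converge in steps 8, 11 and 16.
- 3-Methylfuran-2(5H)-one, 3-bromopropanoyl chloride and angelic acid are bought.

**Route**

Step 1
Reactants: 1 3-bromopropanoyl chloride; 2 ethylene
Product: 3 1-bromo-5-chloropentan-3-one
Conditions: AlCl3 (1.1 equiv), ethylene (1 atm), CH2Cl2, 0 °C
Reagents that add atoms: none
Why: Aliphatic Friedel–Crafts acylation of ethylene, in which the acylium ion adds to ethylene and chloride from AlCl4− captures the β-cation, so the two arms carry different halogens (Br for elimination, Cl as the later alkylation handle).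

Step 2
Reactants: 3 1-bromo-5-chloropentan-3-one; 4 ethylene glycol
Product: 5 2-(2-bromoethyl)-2-(2-chloroethyl)-1,3-dioxolane
Conditions: p-TsOH·H2O (cat.), benzene, reflux, Dean–Stark
Reagents that add atoms: none
Why: Acid-catalysed ketalisation with azeotropic removal of water, conditions that β-halo ketones tolerate because no base is present.

Step 3
Reactants: 5 2-(2-bromoethyl)-2-(2-chloroethyl)-1,3-dioxolane
Product: 6 2-(2-chloroethyl)-2-vinyl-1,3-dioxolane
Conditions: KOt-Bu (1.05 equiv), THF, −20 → 0 °C
Reagents that add atoms: none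
Why: E2 dehydrohalogenation in which the primary bromide eliminates much faster than the primary chloride, so one equivalent of base should give the mono-vinyl ketal with the chloroethyl arm intact.

Step 4
Reactants: 7 3-methylcyclohex-2-en-1-one; 6 2-(2-chloroethyl)-2-vinyl-1,3-dioxolane
Product: 8 (1S,6S,7S)-7-[2-(2-chloroethyl)-1,3-dioxolan-2-yl]-6-methylbicyclo[4.2.0]octan-2-one (cis-fused; exo; C6 = C5 of the target)
Conditions: chiral B-aryl oxazaborolidine (from α,α-diarylprolinol) activated with AlBr3 (50 mol %), 6 (3 equiv), CH2Cl2, −75 °C, hν (λ = 366 nm)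
Reagents that add atoms: none
Why: The enone bound to the chiral Lewis acid absorbs at 366 nm far more strongly than free 7, crosses to its triplet and adds 6 stepwise, the unsubstituted terminus C15 bonding to the α-carbon C10 and the resulting 1,4-diradical (tertiary at C5, secondary at C4) collapsing after spin inversion to form C4–C5; the closest known reaction is the enantioselective intermolecular [2+2] photocycloaddition of 3-substituted cyclohexenones with simple alkenes under AlBr3-activated oxazaborolidines. The four-membered ring is closed by radical–radical recombination of that diradical on the C5–C10 edge of ring B. C5, the only centre carried unchanged to the target, is set by the aryl groups of the catalyst, which shield one face of the bound enone; the cis fusion at C10 follows from the strain of the trans-bicyclo[4.2.0] system and the exo position at C4 from approach anti to the six-membered ring, but neither matters because C10 becomes CH2 in step 5 and C4 is equilibrated in step 16. The step needs head-to-tail regiochemistry, which the β-methyl group should secure by steering the first bond to C10 and by the preference for the secondary radical at C4, and it needs the Lewis acid to stay on the enone carbonyl rather than on the hindered, less basic ketal oxygens, which the low temperature and the quaternary ketal carbon should favour.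

Step 5
Reactants: 8 photoadduct
Product: 9 (S)-3-{(S)-1-[2-(2-chloroethyl)-1,3-dioxolan-2-yl]ethyl}-3-methylcyclohexan-1-one
Conditions: SmI2 (2.5 equiv), t-BuOH (2.2 equiv), THF/DMPU, −78 → 0 °C
Reagents that add atoms: none
Why: Single-electron reduction gives the C9 ketyl, whose cyclobutane opens at the exocyclic C10–C15 bond (the one aligned with the carbonyl π system); the primary C15 radical is reduced and protonated to the C4 methyl and the enolate is protonated at C10, while the primary chloride is inert to SmI2 without HMPA (reductive cleavage of a cyclobutyl ketone).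

Step 6
Reactants: 9 chloro ketone
Product: 10 3,3-ethylenedioxy-4α,5β-dimethyl-10β-H-decalin-9-one (cis-fused; C10 epimers possible)
Conditions: KOt-Bu (1.1 equiv), t-BuOH/THF, 25 → 45 °C
Reagents that add atoms: none
Why: Intramolecular enolate C-alkylation (6-exo-tet) in which, under equilibrating alkoxide conditions, only the C10 enolate can reach C1 through a six-membered transition state (the C8 enolate would have to form a bridged eight-membered ring), closing ring A; E2 of the primary chloride is slow in t-BuOH.

Step 7
Reactants: 10 decalone ketal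
Product: 11 8-hydroxy-3,3-ethylenedioxy-4α,5β-dimethyl-10β-H-decalin-9-one (C8 epimers)
Conditions: KN(SiMe3)2 (1.1 equiv), THF, −78 °C; 2-(phenylsulfonyl)-3-phenyloxaziridine; aq. NH4Cl
Reagents that add atoms: 2-(phenylsulfonyl)-3-phenyloxaziridine, O=S(=O)(N1OC1c1ccccc1)c1ccccc1
Why: Kinetic deprotonation at the C8 methylene (the C10 methine is hindered) and oxidation of the enolate by the N-sulfonyloxaziridine (Davis hydroxylation); the C8 configuration is irrelevant.

Step 8
Reactants: 11 α-ketol
Product: 12 3,3-ethylenedioxy-9-hydroxy-4α,5β-dimethyl-Δ9(10)-octalin-8-one (diosphenol)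
Conditions: Dess–Martin periodinane (1.2 equiv), NaHCO3, CH2Cl2, 25 °C; then Et3N (cat.)
Reagents that add atoms: none
Why: Dess–Martin oxidation of the α-ketol to the 8,9-dione, which should enolise toward the ring fusion to the tetrasubstituted diosphenol (as 3,4-dioxo steroids exist as 4-hydroxy-4-en-3-ones), removing the C8 and C10 stereocentres.

Step 9
Reactants: 12 diosphenol
Product: 13 3,3-ethylenedioxy-4α,5β-dimethyl-8-oxo-Δ9(10)-octalin-9-yl trifluoromethanesulfonate
Conditions: PhNTf2, Et3N, DMAP (cat.), CH2Cl2, 0 → 25 °C
Reagents that add atoms: N-phenylbis(trifluoromethanesulfonimide), O=S(=O)(N(c1ccccc1)S(=O)(=O)C(F)(F)F)C(F)(F)F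
Why: O-Sulfonylation of the acidic enol hydroxyl under mild basic conditions that leave the ketal alone gives the vinyl triflate.

Step 10
Reactants: 13 vinyl triflate
Product: 14 3,3-ethylenedioxy-4α,5β-dimethyl-Δ9(10)-octalin-8-one
Conditions: Pd(OAc)2 (5 mol %), PPh3, HCO2H, n-Bu3N, DMF, 60 °C
Reagents that add atoms: none
Why: Zerovalent palladium formed in situ inserts into the vinyl C–OTf bond, formate delivers hydride with loss of CO2 and reductive elimination gives the enone, completing the 1,2-carbonyl transposition from C9 to C8.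

Step 11
Reactants: 14 enone
Product: 15 3,3-ethylenedioxy-4α,5β-dimethyl-10α-H-decalin-8-one (trans-fused)
Conditions: Li (2.5 equiv), NH3(l)/THF, t-BuOH (1.0 equiv), −78 °C; isoprene; NH4Cl
Reagents that add atoms: none
Why: Birch-type dissolving-metal reduction of the enone, in which the β-carbanion at C10 is protonated axially with continuous overlap to the enolate, giving the trans ring fusion (10α-H, anti to the C5 methyl); the ketal is inert.

Step 12
Reactants: 15 trans-decalone; 16 acetone
Product: 17 3,3-ethylenedioxy-7α-(2-hydroxypropan-2-yl)-4α,5β-dimethyl-10α-H-decalin-8-one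
Conditions: LiN(i-Pr)2 (1.1 equiv), THF, −78 °C; ZnCl2; acetone, −78 °C; aq. NH4Cl
Reagents that add atoms: none
Why: Kinetic enolisation of the trans-fused 8-ketone goes toward C7 (as trans-fused 3-keto steroids enolise toward C2), and the zinc enolate adds to acetone (directed aldol) with the new substituent equatorial; this centre disappears in step 13.

Step 13
Reactants: 17 aldol
Product: 19 3,3-ethylenedioxy-4α,5β-dimethyl-7-(propan-2-ylidene)-10α-H-decalin-8-one, via tertiary mesylate 18 (not isolated)
Conditions: MsCl, Et3N, DMAP (cat.), CH2Cl2, 0 °C; then DBU, 25 °C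
Reagents that add atoms: none
Why: Mesylation of the tertiary aldol followed by E1cB elimination through the C7 enolate gives the conjugated isopropylidene ketone (aldol dehydration).

Step 14
Reactants: 19 isopropylidene ketone
Product: 20 3,3-ethylenedioxy-9α-hydroxy-4α,5β-dimethyl-7-(propan-2-ylidene)-10α-H-decalin-8-one
Conditions: KN(SiMe3)2 (1.1 equiv), THF, −78 °C; 2-(phenylsulfonyl)-3-phenyloxaziridine; aq. NH4Cl
Reagents that add atoms: 2-(phenylsulfonyl)-3-phenyloxaziridine, O=S(=O)(N1OC1c1ccccc1)c1ccccc1
Why: Kinetic α'-deprotonation of the enone at C9 and Davis hydroxylation from the α face, anti to the axial C5 methyl, give the equatorial 9α-alcohol, which is also the thermodynamic epimer of this enolisable centre.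

Step 15
Reactants: 20 α'-hydroxy enone
Product: 21 9α-(tert-butyldimethylsilyloxy)-3,3-ethylenedioxy-4α,5β-dimethyl-7-(propan-2-ylidene)-10α-H-decalin-8-one
Conditions: TBSOTf, 2,6-lutidine, CH2Cl2, −78 → −40 °C
Reagents that add atoms: tert-butyldimethylsilyl trifluoromethanesulfonate, CC(C)(C)[Si](C)(C)OS(=O)(=O)C(F)(F)F
Why: Silylation of the hindered secondary alcohol with the silyl triflate at low temperature, where the dioxolane is not opened; the TBS ether masks O9 through steps 16–21.

Step 16
Reactants: 21 silyl ether ketal
Product: 23 9α-(tert-butyldimethylsilyloxy)-4β,5β-dimethyl-7-(propan-2-ylidene)-10α-H-decalin-3,8-dione, via 4-epi dione 22 (not isolated)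
Conditions: PPTS, acetone/H2O (10:1), 55 °C; then K2CO3, MeOH, 25 °C
Reagents that add atoms: water, O
Why: Acid-catalysed hydrolysis of the strained dioxolane (one oxygen is syn-axial to the C5 methyl) frees the C3 ketone, and base-mediated enolisation should equilibrate C4 to the equatorial 4β-methyl epimer (an axial methyl would be syn-axial to H2 and H10), protonation from the α face anti to the C5 methyl pointing the same way; C9 stays in its equatorial, thermodynamic configuration.

Step 17
Reactants: 23 3,8-dione
Product: 24 9α-(tert-butyldimethylsilyloxy)-3β-hydroxy-4β,5β-dimethyl-7-(propan-2-ylidene)-10α-H-decalin-8-one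
Conditions: LiBH(s-Bu)3 (1.1 equiv), THF, −78 °C; aq. NH4Cl
Reagents that add atoms: none
Why: The bulky hydride attacks C3 from the α face (equatorial attack, the β face being blocked by the syn-axial C5 methyl) to give the axial 3β-alcohol, and should leave the far more hindered, conjugated C8 ketone untouched (diastereoselective ketone reduction).

Step 18
Reactants: 25 3-methylfuran-2(5H)-one
Product: 27 4-methoxybenzyl (Z)-4-hydroxy-2-methylbut-2-enoate, via sodium (Z)-4-hydroxy-2-methylbut-2-enoate 26 (not isolated)
Conditions: NaOH (1.0 equiv), H2O/MeOH, 0 → 25 °C, evaporate; 4-methoxybenzyl chloride, Bu4NI (cat.), DMF, 0 → 25 °C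
Reagents that add atoms: sodium hydroxide, [Na+].[OH-]; 4-methoxybenzyl chloride, COc1ccc(CCl)cc1
Why: Saponification of the butenolide gives the hydroxy carboxylate with the Z geometry fixed by the ring, and O-alkylation of the carboxylate traps it as an ester before it can relactonise; 27 is used at once.

Step 19
Reactants: 27 hydroxy ester; 28 angelic acid
Product: 29 4-methoxybenzyl (Z)-2-methyl-4-{[(Z)-2-methylbut-2-enoyl]oxy}but-2-enoate
Conditions: PPh3, DIAD, THF, 0 °C
Reagents that add atoms: none
Why: Mitsunobu esterification of the primary allylic alcohol under neutral conditions at 0 °C, which avoids lactonisation of 27 and Z→E isomerisation of the angelate.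

Step 20
Reactants: 29 diester
Product: 30 (Z)-2-methyl-4-{[(Z)-2-methylbut-2-enoyl]oxy}but-2-enoic acid
Conditions: CF3CO2H, Et3SiH, CH2Cl2, 0 °C
Reagents that add atoms: none
Why: Acidolysis of the 4-methoxybenzyl ester with hydride capture of the benzyl cation frees the acid without touching either Z-enoate or the allylic ester.

Step 21
Reactants: 24 3β-alcohol; 30 side-chain acid
Product: 31 9-O-tert-butyldimethylsilyl ether of the target (3α-ester)
Conditions: PPh3, DIAD, toluene, 0 → 25 °C
Reagents that add atoms: none
Why: Mitsunobu esterification in which the axial 3β-oxyphosphonium is displaced by the carboxylate from the α face with inversion, giving the equatorial 3α-ester under neutral conditions that do not isomerise the Z-enoates.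

Step 22
Reactants: 31 silyl-protected ester
Product: 32 (1R,2R,4aR,5S,8aR)-5-hydroxy-1,8a-dimethyl-6-oxo-7-(propan-2-ylidene)decahydronaphthalen-2-yl (Z)-2-methyl-4-{[(Z)-2-methylbut-2-enoyl]oxy}but-2-enoate (target CNP0308665.1)
Conditions: HF·pyridine, THF/pyridine, 0 → 25 °C
Reagents that add atoms: none
Why: Fluoride cleavage of the silyl ether under buffered, mildly acidic conditions frees the 9α-hydroxy ketone without acyl migration or enoate isomerisation.

**Compound list**
1 | 3-bromopropanoyl chloride | BrCCC(Cl)=O | starting material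
2 | ethylene | C=C | starting material
3 | 1-bromo-5-chloropentan-3-one | BrCCC(=O)CCCl | intermediate
4 | ethylene glycol | OCCO | starting material
5 | 2-(2-bromoethyl)-2-(2-chloroethyl)-1,3-dioxolane | BrCCC1(CCCl)OCCO1 | intermediate
6 | 2-(2-chloroethyl)-2-vinyl-1,3-dioxolane | C=CC1(CCCl)OCCO1 | intermediate
7 | 3-methylcyclohex-2-en-1-one | CC1=CC(=O)CCC1 | starting material
8 | (1S,6S,7S)-7-[2-(2-chloroethyl)-1,3-dioxolan-2-yl]-6-methylbicyclo[4.2.0]octan-2-one | ClCCC1(OCCO1)[C@H]2C[C@@H]3C(=O)CCC[C@]23C | intermediate
9 | (S)-3-{(S)-1-[2-(2-chloroethyl)-1,3-dioxolan-2-yl]ethyl}-3-methylcyclohexan-1-one | ClCCC1(OCCO1)[C@@H](C)[C@@]2(C)CCCC(=O)C2 | intermediate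
10 | 3,3-ethylenedioxy-4α,5β-dimethyl-10β-H-decalin-9-one (cis-fused epimer drawn) | C1COC2(O1)CC[C@@H]3C(=O)CCC[C@]3(C)[C@@H]2C | intermediate
11 | 8-hydroxy derivative of 10 (C8 epimers, centre left open) | C1COC2(O1)CC[C@@H]3C(=O)C(O)CC[C@]3(C)[C@@H]2C | intermediate
12 | 3,3-ethylenedioxy-9-hydroxy-4α,5β-dimethyl-Δ9(10)-octalin-8-one | C1COC2(O1)CCC3=C(O)C(=O)CC[C@]3(C)[C@@H]2C | intermediate
13 | 9-trifluoromethanesulfonate of 12 | C1COC2(O1)CCC3=C(OS(=O)(=O)C(F)(F)F)C(=O)CC[C@]3(C)[C@@H]2C | intermediate
14 | 3,3-ethylenedioxy-4α,5β-dimethyl-Δ9(10)-octalin-8-one | C1COC2(O1)CCC3=CC(=O)CC[C@]3(C)[C@@H]2C | intermediate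
15 | 3,3-ethylenedioxy-4α,5β-dimethyl-10α-H-decalin-8-one | C1COC2(O1)CC[C@H]3CC(=O)CC[C@]3(C)[C@@H]2C | intermediate
16 | acetone | CC(C)=O | starting material
17 | 7α-(2-hydroxypropan-2-yl) derivative of 15 | C1COC2(O1)CC[C@H]3CC(=O)[C@H](C(C)(C)O)C[C@]3(C)[C@@H]2C | intermediate
18 | methanesulfonate of 17 (not isolated) | C1COC2(O1)CC[C@H]3CC(=O)[C@H](C(C)(C)OS(C)(=O)=O)C[C@]3(C)[C@@H]2C | intermediate
19 | 3,3-ethylenedioxy-4α,5β-dimethyl-7-(propan-2-ylidene)-10α-H-decalin-8-one | C1COC2(O1)CC[C@H]3CC(=O)C(=C(C)C)C[C@]3(C)[C@@H]2C | intermediate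
20 | 9α-hydroxy derivative of 19 | C1COC2(O1)CC[C@H]3[C@H](O)C(=O)C(=C(C)C)C[C@]3(C)[C@@H]2C | intermediate
21 | 9α-tert-butyldimethylsilyl ether of 20 | C1COC2(O1)CC[C@H]3[C@H](O[Si](C)(C)C(C)(C)C)C(=O)C(=C(C)C)C[C@]3(C)[C@@H]2C | intermediate
22 | 4-epi dione: 9α-(TBSO)-4α,5β-dimethyl-7-(propan-2-ylidene)-10α-H-decalin-3,8-dione (not isolated) | O=C1CC[C@H]2[C@H](O[Si](C)(C)C(C)(C)C)C(=O)C(=C(C)C)C[C@]2(C)[C@@H]1C | intermediate
23 | 9α-(TBSO)-4β,5β-dimethyl-7-(propan-2-ylidene)-10α-H-decalin-3,8-dione | O=C1CC[C@H]2[C@H](O[Si](C)(C)C(C)(C)C)C(=O)C(=C(C)C)C[C@]2(C)[C@H]1C | intermediate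
24 | 9α-(TBSO)-3β-hydroxy-4β,5β-dimethyl-7-(propan-2-ylidene)-10α-H-decalin-8-one | O[C@H]1CC[C@H]2[C@H](O[Si](C)(C)C(C)(C)C)C(=O)C(=C(C)C)C[C@]2(C)[C@H]1C | intermediate
25 | 3-methylfuran-2(5H)-one | CC1=CCOC1=O | starting material
26 | sodium (Z)-4-hydroxy-2-methylbut-2-enoate (not isolated) | OC/C=C(/C)C(=O)[O-].[Na+] | intermediate
27 | 4-methoxybenzyl (Z)-4-hydroxy-2-methylbut-2-enoate | OC/C=C(/C)C(=O)OCc1ccc(OC)cc1 | intermediate
28 | angelic acid | C/C=C(/C)C(O)=O | starting material
29 | 4-methoxybenzyl (Z)-2-methyl-4-{[(Z)-2-methylbut-2-enoyl]oxy}but-2-enoate | C/C=C(/C)C(=O)OC/C=C(/C)C(=O)OCc1ccc(OC)cc1 | intermediate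
30 | (Z)-2-methyl-4-{[(Z)-2-methylbut-2-enoyl]oxy}but-2-enoic acid | C/C=C(/C)C(=O)OC/C=C(/C)C(O)=O | intermediate
31 | 9-O-tert-butyldimethylsilyl ether of the target | C/C=C(/C)C(=O)OC/C=C(/C)C(=O)O[C@@H]1CC[C@H]2[C@H](O[Si](C)(C)C(C)(C)C)C(=O)C(=C(C)C)C[C@]2(C)[C@H]1C | intermediate
32 | CNP0308665.1 | C/C=C(/C)C(=O)OC/C=C(/C)C(=O)O[C@@H]1CC[C@H]2[C@H](O)C(=O)C(=C(C)C)C[C@]2(C)[C@H]1C | target

**Step count and risks**
Total steps: 22. Longest linear sequence: 19 (steps 1–17, 21, 22); steps 18–20 build the side-chain acid.

Step 4 (key step). The ketal oxygens of 6, present in excess, may compete for the AlBr3-activated Lewis acid or be ionised by it, so that free 7 reacts in a racemic background process; head-to-head addition is a second leak. Fallback: 7 and 6 are irradiated without Lewis acid (λ = 350 nm, CH2Cl2, −40 °C), the classical uncatalysed enone–alkene photocycloaddition, which gives 8 as a racemate together with its enantiomer ent-8 F1. The antipodes are separated by preparative supercritical-fluid chromatography on a polysaccharide chiral stationary phase. The fallback sets out from 6 and 7 and returns at 8.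

Step 16. Thermodynamic equilibration at C4 may be incomplete or only weakly biased (the equatorial preference is estimated as modest), leaving 4-epi material. Fallback under kinetic control: the crude mixture of 22 and 23 obtained from 21 is converted with Me3SiI and (Me3Si)2NH (CH2Cl2, −20 °C) into the more substituted Δ3(4) trimethylsilyl enol ether F2, which removes the C4 centre. Protodesilylation at −78 °C (Bu4NF/AcOH, THF) then delivers the proton to C4 axially from the α face, anti to the C5 methyl, to give 23. The fallback sets out from 21 and returns at 23.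

Step 21. E2 loss of the axial oxyphosphonium (anti-periplanar axial hydrogens at C2 and C4) may outpace SN2 displacement by the weakly acidic, bulky enoic acid, giving ring A olefins. Fallback that separates inversion from acylation: Mitsunobu reaction of 24 with 4-nitrobenzoic acid (more acidic, faster displacement; PPh3, DIAD, toluene) gives the inverted 3α-(4-nitrobenzoate) F3. Methanolysis (K2CO3, MeOH, 0 °C) gives the equatorial 3α-alcohol F4. Yamaguchi esterification with 30 (2,4,6-trichlorobenzoyl chloride, Et3N, toluene; then F4 and sub-stoichiometric DMAP) gives 31 with retention. The fallback sets out from 24 and returns at 31.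

**Further compounds**
F1 | step 4 | (1R,6R,7R)-7-[2-(2-chloroethyl)-1,3-dioxolan-2-yl]-6-methylbicyclo[4.2.0]octan-2-one (ent-8) | ClCCC1(OCCO1)[C@@H]2C[C@H]3C(=O)CCC[C@@]23C
F2 | step 16 | 9α-(TBSO)-5β-methyl-4-methyl-7-(propan-2-ylidene)-3-(trimethylsilyloxy)-10α-H-Δ3(4)-octalin-8-one | C[Si](C)(C)OC1CC[C@H]2[C@H](O[Si](C)(C)C(C)(C)C)C(=O)C(=C(C)C)C[C@]2(C)C=1C
F3 | step 21 | 9α-(TBSO)-4β,5β-dimethyl-8-oxo-7-(propan-2-ylidene)-10α-H-decalin-3α-yl 4-nitrobenzoate | O=C(O[C@@H]1CC[C@H]2[C@H](O[Si](C)(C)C(C)(C)C)C(=O)C(=C(C)C)C[C@]2(C)[C@H]1C)c1ccc(cc1)[N+](=O)[O-]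
F4 | step 21 | 9α-(TBSO)-3α-hydroxy-4β,5β-dimethyl-7-(propan-2-ylidene)-10α-H-decalin-8-one | O[C@@H]1CC[C@H]2[C@H](O[Si](C)(C)C(C)(C)C)C(=O)C(=C(C)C)C[C@]2(C)[C@H]1C
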